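**Retrosynthetic overview**

1. Core numbering (6-oxabicyclo[3.2.1]octane): C1 = quaternary bridgehead with the dienyl chain, C2 = methyl carbinol, C3/C4 = CH2, C5 = oxygen-bearing bridgehead, O6, C7 = OCH2 carbon, C8 = CH with the hydroxypropyl chain, Cx = CH(CH3)CHO carbon on C5.
2. Feature used: C1 sits between C7 and the tertiary carbinol C2, so once C7 is a lactone carbonyl the C1–C2 bond is an aldol bond. It is cut to a C1 lactone enolate (from a C1 bromide) and a methyl ketone on the chain from C5.
3. The triene is cut at C(CH3)=CH (Julia–Kocienski) into an aldehyde on the C1 chain and an allylic sulfone from cis-α-irone; C7 is reduced from lactone to ether after the ring closure.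
4. The γ-lactone (C7, O6, C5, C8, C1) comes from a Roche-ester-derived Cx ketone: propiolate addition sets C5, cuprate addition/lactonisation and hydrogenation set C8, allylation and bromination load C1.
5. Ring order: γ-lactone first, then the cyclohexane ring C1–C2–C3–C4–C5–C8 (key step); the cyclohexene ring arrives ready-made with the irone.

Key step: step 11

Assumption: enantiopure cis-α-irone 30, (E)-4-[(1R,5S)-2,5,6,6-tetramethylcyclohex-2-en-1-yl]but-3-en-2-one, is taken as available by resolution of commercial α-irone.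

Remark on the design: the C1 chain is carried as an allyl group, because an ether oxygen in that chain could capture the C7 oxocarbenium ion of step 13. The C2 hydroxyl is capped as a TMS ether from step 14 to step 21, because the free hydroxyl would close a six-membered lactol onto the aldehyde of step 16. Atom labels C1–C8 and Cx in names are those of the overview.

**Route**

Step 1
Reactants: 1 methyl (R)-3-hydroxy-2-methylpropanoate
Product: 2 methyl (R)-3-[(tert-butyldimethylsilyl)oxy]-2-methylpropanoate
Conditions: TBSCl, imidazole, CH2Cl2, 0 °C → rt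
Reagents that add atoms: tert-butyldimethylsilyl chloride, C[Si](C)(Cl)C(C)(C)C
Why: Imidazole-promoted silyl ether formation on a primary alcohol, which leaves the stereocentre untouched.

Step 2
Reactants: 2 methyl (R)-3-[(tert-butyldimethylsilyl)oxy]-2-methylpropanoate
Product: 3 (R)-3-[(tert-butyldimethylsilyl)oxy]-N-methoxy-N,2-dimethylpropanamide
Conditions: MeNH(OMe)·HCl, i-PrMgCl, THF, −20 → 0 °C
Reagents that add atoms: N,O-dimethylhydroxylamine hydrochloride, CNOC.Cl
Why: Weinreb amide formation by aminolysis of the ester with the magnesium amide is fast at low temperature and should not epimerise the α-centre.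

Step 3
Reactants: 3 (R)-3-[(tert-butyldimethylsilyl)oxy]-N-methoxy-N,2-dimethylpropanamide; 4 2-(2-bromoethyl)-2-methyl-1,3-dioxolane
Product: 6 (R)-1-[(tert-butyldimethylsilyl)oxy]-2-methyl-5-(2-methyl-1,3-dioxolan-2-yl)pentan-3-one, via Grignard reagent 5 (not isolated)
Conditions: 4, Mg, THF, rt; then 3, THF, 0 °C; aq. NH4Cl
Reagents that add atoms: none
Why: Grignard addition to a Weinreb amide stops at the ketone because the chelated tetrahedral intermediate survives until work-up, and the dioxolane keeps the future C2 ketone masked.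

Step 4
Reactants: 6 (R)-1-[(tert-butyldimethylsilyl)oxy]-2-methyl-5-(2-methyl-1,3-dioxolan-2-yl)pentan-3-one; 7 ethyl propiolate
Product: 9 ethyl (S)-4-hydroxy-4-[(R)-1-[(tert-butyldimethylsilyl)oxy]propan-2-yl]-6-(2-methyl-1,3-dioxolan-2-yl)hex-2-ynoate, via lithium acetylide 8 (not isolated)
Conditions: 7, LiN(SiMe3)2, THF, −78 °C; then 6, −78 °C; aq. NH4Cl
Reagents that add atoms: none
Why: 1,2-Addition of the lithium acetylide to the ketone should follow the Felkin–Anh model, with the non-chelating CH2OTBS group anti to the nucleophile, which sets C5 (S) with the Cx methyl and the new oxygen syn along the CH2O–Cx–C5–C8 zigzag; the minor C5 epimer would be removed by chromatography.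

Step 5
Reactants: 10 3-bromopropan-1-ol
Product: 11 (3-bromopropoxy)triisopropylsilane
Conditions: TIPSCl, imidazole, CH2Cl2, rt
Reagents that add atoms: triisopropylsilyl chloride, CC(C)[Si](Cl)(C(C)C)C(C)C
Why: Standard silylation of a primary alcohol; TIPS is chosen so that this ether outlasts the TBS ether in step 21.

Step 6
Reactants: 9 ethyl (S)-4-hydroxy-4-[(R)-1-[(tert-butyldimethylsilyl)oxy]propan-2-yl]-6-(2-methyl-1,3-dioxolan-2-yl)hex-2-ynoate; 11 (3-bromopropoxy)triisopropylsilane
Product: 14 (S)-5-[(R)-1-[(tert-butyldimethylsilyl)oxy]propan-2-yl]-5-[2-(2-methyl-1,3-dioxolan-2-yl)ethyl]-4-[3-(triisopropylsilyloxy)propyl]furan-2(5H)-one, via Grignard reagent 12 (not isolated), via hydroxy enoate 13 (not isolated)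
Conditions: 11, Mg, THF, rt (3 equiv of 12); CuI (1.5 equiv), THF, −78 °C; then 9, −78 → −20 °C; aq. NH4Cl, rt
Reagents that add atoms: none
Why: Syn carbocupration of the ynoate (cuprate conjugate addition) puts the C8 chain on the carbon bonded to C5 and leaves the ester cis to the tertiary alkoxide, so the (Z)-hydroxy enoate lactonises to the butenolide.

Step 7
Reactants: 14 the butenolide of step 6
Product: 15 (4S,5R)-5-[(R)-1-[(tert-butyldimethylsilyl)oxy]propan-2-yl]-5-[2-(2-methyl-1,3-dioxolan-2-yl)ethyl]-4-[3-(triisopropylsilyloxy)propyl]dihydrofuran-2(3H)-one (C8–H cis to the C4 chain, C8 chain cis to Cx)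
Conditions: H2 (4 atm), 5% Rh/Al2O3, EtOAc, rt
Reagents that add atoms: none
Why: Heterogeneous hydrogenation of the trisubstituted butenolide should deliver hydrogen to the ring face that carries the unbranched C4 chain, anti to the α-branched Cx group on C5, which sets C8.

Step 8
Reactants: 15 the saturated lactone of step 7; 16 allyl bromide
Product: 18 α-allyl lactone (3-allyl derivative of 15, both C1 epimers), via lithium enolate 17 (not isolated)
Conditions: LiN(i-Pr)2, THF, −78 °C; then 16, DMPU, −78 → −40 °C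
Reagents that add atoms: none
Why: Alkylation of the lactone lithium enolate with a reactive allylic bromide; the new C1 centre is of no consequence because steps 9 and 11 erase it.

Step 9
Reactants: 18 α-allyl lactone
Product: 20 α-allyl-α-bromo lactone (3-allyl-3-bromo derivative of 15, both C1 epimers, dioxolane intact), via lithium enolate 19 (not isolated)
Conditions: LiN(i-Pr)2, THF, −78 °C; then CBr4, −78 °C; aq. NH4Cl
Reagents that add atoms: carbon tetrabromide, BrC(Br)(Br)Br
Why: Electrophilic bromination of the fully substituted lactone enolate gives the tertiary α-bromo lactone, and either C1 epimer serves.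

Step 10
Reactants: 20 α-allyl-α-bromo lactone with the dioxolane
Product: 21 α-allyl-α-bromo γ-lactone with a 3-oxobutyl chain on C5 (both C1 epimers; C5, C8 and Cx as in 15)
Conditions: PPTS, acetone/H2O, 50 °C
Reagents that add atoms: water, O
Why: Mild acid-catalysed hydrolysis of the dioxolane under conditions that primary TBS and TIPS ethers and the tertiary α-bromo lactone should tolerate.

Step 11
Reactants: 21 α-allyl-α-bromo γ-lactone with the 3-oxobutyl chain
Product: 23 1-allyl-5-[(R)-1-[(tert-butyldimethylsilyl)oxy]propan-2-yl]-2-hydroxy-2-methyl-8-[3-(triisopropylsilyloxy)propyl]-6-oxabicyclo[3.2.1]octan-7-one (C2–OH equatorial, C8 chain on the O6–C7 side), via samarium enolate 22 (not isolated)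
Conditions: SmI2 (2.5 equiv), THF, −78 °C, slow addition of 21; aq. NH4Cl at −78 °C
Reagents that add atoms: none
Why: SmI2 (divalent samarium) transfers two electrons to the tertiary C1–Br bond and gives the trivalent samarium enolate 22 at C1 only, with no base present that could enolise the methyl ketone; the closest known reaction type is the SmI2-promoted intramolecular Reformatsky reaction of α-bromo esters and lactones with ketones. The enolate carbon C1 then attacks the ketone carbon C2 in a 6-(enolexo)-exo-trig closure, which forms the cyclohexane ring C1–C2–C3–C4–C5–C8 and turns the γ-lactone into the 6-oxabicyclo[3.2.1]octan-7-one. C1 is set by the tether: the three-atom chain hangs from C5 and can reach C1 only on the lactone face syn to the C5–C4 bond, so both C1 epimers of 21 converge on one configuration with the allyl group exo. C2 is set by chelation of samarium between the enolate oxygen and the ketone oxygen in a chair-like transition state, which places the new hydroxyl gauche to C7 (equatorial) and the methyl group axial, anti to C7. The step needs reduction of C–Br ahead of the dialkyl ketone and C–C bond formation ahead of enolate protonation; the first is secured by the easy reduction of a tertiary α-bromo lactone at −78 °C without HMPA, the second by the ketone held close on the C5 tether and the absence of a proton source. The C8 chain lies on the face opposite to the tether, so only C8–H faces the incoming ketone.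

Step 12
Reactants: 23 the bicyclic hydroxy lactone
Product: 24 the corresponding C7 lactol (7-hydroxy-6-oxabicyclo[3.2.1]octane, both anomers)
Conditions: i-Bu2AlH (2.2 equiv), CH2Cl2, −78 °C; aq. potassium sodium tartrate (KNaC4H4O6)
Reagents that add atoms: none
Why: Partial reduction of a γ-lactone with i-Bu2AlH stops at the lactol at −78 °C because the aluminium hemiacetal does not collapse; one equivalent is consumed by the C2 hydroxyl.

Step 13
Reactants: 24 the C7 lactol
Product: 25 1-allyl-5-[(R)-1-[(tert-butyldimethylsilyl)oxy]propan-2-yl]-2-methyl-8-[3-(triisopropylsilyloxy)propyl]-6-oxabicyclo[3.2.1]octan-2-ol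
Conditions: Et3SiH (excess), BF3·OEt2, CH2Cl2, −78 → −40 °C
Reagents that add atoms: none
Why: Ionic hydrogenation: BF3·OEt2 ionises the lactol to the cyclic C7 oxocarbenium ion, which excess silane should reduce at low temperature before the silyl ethers or the tertiary alcohol can intervene.

Step 14
Reactants: 25 the bicyclic ether alcohol
Product: 26 the C2 trimethylsilyl ether of 25
Conditions: TMSOTf, 2,6-lutidine, CH2Cl2, −78 °C
Reagents that add atoms: trimethylsilyl trifluoromethanesulfonate, C[Si](C)(C)OS(=O)(=O)C(F)(F)F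
Why: Silyl triflate silylation caps the hindered tertiary C2 hydroxyl with a group that step 21 removes together with the TBS ether.

Step 15
Reactants: 26 the C2 trimethylsilyl ether
Product: 28 primary alcohol (C1 chain = 3-hydroxypropyl), via alkylborane 27 (not isolated)
Conditions: 9-BBN, THF, 0 °C → rt; then H2O2, aq. NaOH, 0 °C
Reagents that add atoms: hydrogen peroxide, OO
Why: Hydroboration–oxidation of the terminal alkene with 9-BBN is anti-Markovnikov and should leave the silyl ethers and the cyclic ether alone.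

Step 16
Reactants: 28 the primary alcohol
Product: 29 aldehyde (C1 chain = 3-oxopropyl)
Conditions: Dess–Martin periodinane, NaHCO3, CH2Cl2, 0 °C → rt
Reagents that add atoms: none
Why: Dess–Martin oxidation of a primary alcohol to the aldehyde under buffered conditions, with the C2 oxygen blocked against lactol formation.

Step 17
Reactants: 30 cis-α-irone, (E)-4-[(1R,5S)-2,5,6,6-tetramethylcyclohex-2-en-1-yl]but-3-en-2-one
Product: 31 (E)-4-[(1R,5S)-2,5,6,6-tetramethylcyclohex-2-en-1-yl]but-3-en-2-ol (both carbinol epimers)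
Conditions: NaBH4, CeCl3·7H2O, MeOH, 0 °C
Reagents that add atoms: none
Why: Luche 1,2-reduction of the enone under near-neutral conditions avoids γ-deprotonation, so the ring stereocentres and the position of the ring double bond are kept; the new carbinol centre is immaterial.

Step 18
Reactants: 31 the allylic alcohol
Product: 32 allylic 1-phenyl-1H-tetrazol-5-yl sulfide
Conditions: 1-phenyl-1H-tetrazole-5-thiol, PPh3, DIAD, THF, 0 °C → rt
Reagents that add atoms: 1-phenyl-1H-tetrazole-5-thiol, SC1=NN=NN1c2ccccc2
Why: Mitsunobu thioetherification with the acidic thiol should proceed by direct SN2 displacement, because the SN2' terminus is the hindered ring carbon next to the gem-dimethyl group.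

Step 19
Reactants: 32 the allylic sulfide
Product: 33 allylic 1-phenyl-1H-tetrazol-5-yl sulfone
Conditions: (NH4)6Mo7O24·4H2O (cat.), 30% H2O2, EtOH, 0 °C → rt
Reagents that add atoms: hydrogen peroxide, OO
Why: Molybdate-catalysed peroxide oxidation of sulfide to sulfone is selective for sulfur over the di- and trisubstituted alkenes.

Step 20
Reactants: 29 the aldehyde; 33 the allylic sulfone
Product: 35 (E,E)-triene, fully silylated (C2–OTMS, Cx–CH2OTBS, C8 chain OTIPS), via sulfonyl carbanion 34 (not isolated)
Conditions: 33, KN(SiMe3)2, DME, −60 °C; then 29, −60 °C → rt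
Reagents that add atoms: none
Why: Julia–Kocienski olefination: the α-sulfonyl allylic carbanion adds to the aldehyde through its α-carbon, and Smiles rearrangement with loss of SO2 and the tetrazolone forms the C(CH3)=CH bond, expected to favour the E isomer through an open transition state with the potassium counter-ion in a polar solvent.

Step 21
Reactants: 35 the silylated triene
Product: 36 diol (free C2–OH and Cx–CH2OH, C8 chain still OTIPS)
Conditions: CSA (cat.), MeOH/CH2Cl2, 0 °C
Reagents that add atoms: none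
Why: Acid-catalysed methanolysis should cleave the tertiary TMS ether and the primary TBS ether much faster than the primary TIPS ether (selective silyl ether solvolysis).

Step 22
Reactants: 36 the diol
Product: 37 Cx aldehyde with the C8 chain still OTIPS
Conditions: Dess–Martin periodinane, NaHCO3, CH2Cl2, 0 °C
Reagents that add atoms: none
Why: Dess–Martin oxidation touches only the primary alcohol, since the tertiary C2 hydroxyl cannot be oxidised, and the buffered medium avoids epimerisation at Cx and β-elimination of O6.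

Step 23
Reactants: 37 the TIPS-protected aldehyde
Product: 38 the target, CNP0419303.1
Conditions: HF·pyridine, pyridine, THF, 0 °C → rt
Reagents that add atoms: none
Why: Buffered HF·pyridine desilylation removes the primary TIPS ether under weakly acidic, non-basic conditions that should neither epimerise the α-methyl aldehyde nor open the C5–O6 bond by β-elimination.

**Compound list**

1 | methyl (R)-3-hydroxy-2-methylpropanoate | COC(=O)[C@H](C)CO | starting material
2 | methyl (R)-3-[(tert-butyldimethylsilyl)oxy]-2-methylpropanoate | COC(=O)[C@H](C)CO[Si](C)(C)C(C)(C)C | intermediate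
3 | (R)-3-[(tert-butyldimethylsilyl)oxy]-N-methoxy-N,2-dimethylpropanamide | CON(C)C(=O)[C@H](C)CO[Si](C)(C)C(C)(C)C | intermediate
4 | 2-(2-bromoethyl)-2-methyl-1,3-dioxolane | CC1(CCBr)OCCO1 | starting material
5 | [2-(2-methyl-1,3-dioxolan-2-yl)ethyl]magnesium bromide | CC1(CC[Mg]Br)OCCO1 | intermediate
6 | (R)-1-[(tert-butyldimethylsilyl)oxy]-2-methyl-5-(2-methyl-1,3-dioxolan-2-yl)pentan-3-one | CC1(CCC(=O)[C@H](C)CO[Si](C)(C)C(C)(C)C)OCCO1 | intermediate
7 | ethyl propiolate | CCOC(=O)C#C | starting material
8 | ethyl 3-lithiopropiolate | CCOC(=O)C#C[Li] | intermediate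
9 | ethyl (S)-4-hydroxy-4-[(R)-1-[(tert-butyldimethylsilyl)oxy]propan-2-yl]-6-(2-methyl-1,3-dioxolan-2-yl)hex-2-ynoate | CCOC(=O)C#C[C@](O)(CCC1(C)OCCO1)[C@H](C)CO[Si](C)(C)C(C)(C)C | intermediate
10 | 3-bromopropan-1-ol | OCCCBr | starting material
11 | (3-bromopropoxy)triisopropylsilane | BrCCCO[Si](C(C)C)(C(C)C)C(C)C | intermediate
12 | [3-(triisopropylsilyloxy)propyl]magnesium bromide | Br[Mg]CCCO[Si](C(C)C)(C(C)C)C(C)C | intermediate
13 | ethyl (Z)-4-hydroxy-4-[(R)-1-[(tert-butyldimethylsilyl)oxy]propan-2-yl]-6-(2-methyl-1,3-dioxolan-2-yl)-3-[3-(triisopropylsilyloxy)propyl]hex-2-enoate (formed as its magnesium alkoxide; C5 as in 9) | CCOC(=O)/C=C(CCCO[Si](C(C)C)(C(C)C)C(C)C)\[C@](O)(CCC1(C)OCCO1)[C@H](C)CO[Si](C)(C)C(C)(C)C | intermediate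
14 | (S)-5-[(R)-1-[(tert-butyldimethylsilyl)oxy]propan-2-yl]-5-[2-(2-methyl-1,3-dioxolan-2-yl)ethyl]-4-[3-(triisopropylsilyloxy)propyl]furan-2(5H)-one | O=C1O[C@]([C@H](C)CO[Si](C)(C)C(C)(C)C)(CCC2(C)OCCO2)C(CCCO[Si](C(C)C)(C(C)C)C(C)C)=C1 | intermediate
15 | (4S,5R)-5-[(R)-1-[(tert-butyldimethylsilyl)oxy]propan-2-yl]-5-[2-(2-methyl-1,3-dioxolan-2-yl)ethyl]-4-[3-(triisopropylsilyloxy)propyl]dihydrofuran-2(3H)-one | O=C1O[C@]([C@H](C)CO[Si](C)(C)C(C)(C)C)(CCC2(C)OCCO2)[C@@H](CCCO[Si](C(C)C)(C(C)C)C(C)C)C1 | intermediate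
16 | allyl bromide | C=CCBr | starting material
17 | lithium enolate of 15 | [Li]OC1O[C@]([C@H](C)CO[Si](C)(C)C(C)(C)C)(CCC2(C)OCCO2)[C@@H](CCCO[Si](C(C)C)(C(C)C)C(C)C)C=1 | intermediate
18 | 3-allyl derivative of 15 (both C1 epimers) | O=C1O[C@]([C@H](C)CO[Si](C)(C)C(C)(C)C)(CCC2(C)OCCO2)[C@@H](CCCO[Si](C(C)C)(C(C)C)C(C)C)C1CC=C | intermediate
19 | lithium enolate of 18 | [Li]OC1O[C@]([C@H](C)CO[Si](C)(C)C(C)(C)C)(CCC2(C)OCCO2)[C@@H](CCCO[Si](C(C)C)(C(C)C)C(C)C)C=1CC=C | intermediate
20 | 3-allyl-3-bromo derivative of 15 (both C1 epimers) | O=C1O[C@]([C@H](C)CO[Si](C)(C)C(C)(C)C)(CCC2(C)OCCO2)[C@@H](CCCO[Si](C(C)C)(C(C)C)C(C)C)C1(Br)CC=C | intermediate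
21 | 3-allyl-3-bromo-5-[(R)-1-[(tert-butyldimethylsilyl)oxy]propan-2-yl]-5-(3-oxobutyl)-4-[3-(triisopropylsilyloxy)propyl]dihydrofuran-2(3H)-one (both C1 epimers; C5 and C8 as in 15) | O=C1O[C@]([C@H](C)CO[Si](C)(C)C(C)(C)C)(CCC(C)=O)[C@@H](CCCO[Si](C(C)C)(C(C)C)C(C)C)C1(Br)CC=C | intermediate
22 | samarium enolate of the debrominated lactone (trivalent samarium on the enolate oxygen) | I[Sm](I)OC1O[C@]([C@H](C)CO[Si](C)(C)C(C)(C)C)(CCC(C)=O)[C@@H](CCCO[Si](C(C)C)(C(C)C)C(C)C)C=1CC=C | intermediate
23 | 1-allyl-5-[(R)-1-[(tert-butyldimethylsilyl)oxy]propan-2-yl]-2-hydroxy-2-methyl-8-[3-(triisopropylsilyloxy)propyl]-6-oxabicyclo[3.2.1]octan-7-one (core configured as in the target) | C=CC[C@]12C(=O)O[C@]([C@H](C)CO[Si](C)(C)C(C)(C)C)(CC[C@]1(C)O)[C@H]2CCCO[Si](C(C)C)(C(C)C)C(C)C | intermediate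
24 | C7 lactol of 23 (both anomers) | C=CC[C@]12C(O)O[C@]([C@H](C)CO[Si](C)(C)C(C)(C)C)(CC[C@]1(C)O)[C@H]2CCCO[Si](C(C)C)(C(C)C)C(C)C | intermediate
25 | 1-allyl-5-[(R)-1-[(tert-butyldimethylsilyl)oxy]propan-2-yl]-2-methyl-8-[3-(triisopropylsilyloxy)propyl]-6-oxabicyclo[3.2.1]octan-2-ol | C=CC[C@]12CO[C@]([C@H](C)CO[Si](C)(C)C(C)(C)C)(CC[C@]1(C)O)[C@H]2CCCO[Si](C(C)C)(C(C)C)C(C)C | intermediate
26 | C2 trimethylsilyl ether of 25 | C=CC[C@]12CO[C@]([C@H](C)CO[Si](C)(C)C(C)(C)C)(CC[C@]1(C)O[Si](C)(C)C)[C@H]2CCCO[Si](C(C)C)(C(C)C)C(C)C | intermediate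
27 | B-alkyl-9-borabicyclo[3.3.1]nonane from 26 (boron on the terminal carbon of the C1 chain) | C1CCC2CCCC(C1)B2CCC[C@]34CO[C@]([C@H](C)CO[Si](C)(C)C(C)(C)C)(CC[C@]3(C)O[Si](C)(C)C)[C@H]4CCCO[Si](C(C)C)(C(C)C)C(C)C | intermediate
28 | primary alcohol, C1 chain = 3-hydroxypropyl | OCCC[C@]12CO[C@]([C@H](C)CO[Si](C)(C)C(C)(C)C)(CC[C@]1(C)O[Si](C)(C)C)[C@H]2CCCO[Si](C(C)C)(C(C)C)C(C)C | intermediate
29 | aldehyde, C1 chain = 3-oxopropyl | O=CCC[C@]12CO[C@]([C@H](C)CO[Si](C)(C)C(C)(C)C)(CC[C@]1(C)O[Si](C)(C)C)[C@H]2CCCO[Si](C(C)C)(C(C)C)C(C)C | intermediate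
30 | cis-α-irone, (E)-4-[(1R,5S)-2,5,6,6-tetramethylcyclohex-2-en-1-yl]but-3-en-2-one | CC1=CC[C@H](C)C(C)(C)[C@@H]1/C=C/C(C)=O | starting material
31 | (E)-4-[(1R,5S)-2,5,6,6-tetramethylcyclohex-2-en-1-yl]but-3-en-2-ol (both carbinol epimers) | CC1=CC[C@H](C)C(C)(C)[C@@H]1/C=C/C(C)O | intermediate
32 | 1-phenyl-5-{[(E)-4-[(1R,5S)-2,5,6,6-tetramethylcyclohex-2-en-1-yl]but-3-en-2-yl]sulfanyl}-1H-tetrazole | CC1=CC[C@H](C)C(C)(C)[C@@H]1/C=C/C(C)SC2=NN=NN2c3ccccc3 | intermediate
33 | 1-phenyl-5-{[(E)-4-[(1R,5S)-2,5,6,6-tetramethylcyclohex-2-en-1-yl]but-3-en-2-yl]sulfonyl}-1H-tetrazole | CC1=CC[C@H](C)C(C)(C)[C@@H]1/C=C/C(C)S(=O)(=O)C2=NN=NN2c3ccccc3 | intermediate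
34 | potassium α-sulfonyl carbanion of 33 | CC1=CC[C@H](C)C(C)(C)[C@@H]1/C=C/[C-](C)S(=O)(=O)C2=NN=NN2c3ccccc3.[K+] | intermediate
35 | (E,E)-triene with C2–OTMS, Cx–CH2OTBS and C8-chain OTIPS | CC1=CC[C@H](C)C(C)(C)[C@@H]1/C=C/C(C)=C/CC[C@]12CO[C@]([C@H](C)CO[Si](C)(C)C(C)(C)C)(CC[C@]1(C)O[Si](C)(C)C)[C@H]2CCCO[Si](C(C)C)(C(C)C)C(C)C | intermediate
36 | diol with free C2–OH and Cx–CH2OH, C8-chain OTIPS | CC1=CC[C@H](C)C(C)(C)[C@@H]1/C=C/C(C)=C/CC[C@]12CO[C@]([C@H](C)CO)(CC[C@]1(C)O)[C@H]2CCCO[Si](C(C)C)(C(C)C)C(C)C | intermediate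
37 | Cx aldehyde with C8-chain OTIPS | CC1=CC[C@H](C)C(C)(C)[C@@H]1/C=C/C(C)=C/CC[C@]12CO[C@]([C@H](C)C=O)(CC[C@]1(C)O)[C@H]2CCCO[Si](C(C)C)(C(C)C)C(C)C | intermediate
38 | CNP0419303.1 | CC1=CC[C@H](C)C(C)(C)[C@@H]1/C=C/C(C)=C/CC[C@]12CO[C@]([C@H](C)C=O)(CC[C@]1(C)O)[C@H]2CCCO | target

**Step count and risks**

Total step count: 23. Longest linear sequence: 19 steps (steps 1–4, 6–16 and 20–23). Steps 17–19 make the sulfone and step 5 makes the silyl bromide.

The three steps most likely to fail:

1. Step 11 (key step). What may go wrong: the samarium enolate is protonated before it closes, the samarium aldolate reverts by retro-aldol cleavage on warming, or closure through a non-chelated transition state erodes the C2 selectivity. The fallback sets out from 15 and comes back at 23. It makes the C1 enolate by conjugate addition instead of by reduction. Lactone 15 is deprotonated with LiN(i-Pr)2 and treated with dimethylmethyleneiminium iodide (Eschenmoser's salt) to give the Mannich base F1. Methylation with MeI and elimination with DBU give the α-methylene lactone F2. PPTS in wet acetone frees the ketone and gives the α-methylene keto lactone F3. (CH2=CH)2CuLi in THF at −78 °C adds a vinyl group to the exocyclic methylene carbon, which builds the C1 allyl group and the C1 lithium enolate in one event. The enolate closes onto the ketone through a lithium-chelated chair (tandem conjugate addition–aldol cyclisation) and gives 23.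

2. Step 20. What may go wrong: weak geometric control in forming the trisubstituted C(CH3)=CH bond, together with partial γ-attack of the allylic carbanion on the aldehyde. The fallback sets out from 31, uses aldehyde 29 and comes back at 35. It is a Horner–Wittig sequence with stereospecific elimination. Alcohol 31 is converted with MsCl/Et3N and then LiCl into the allylic chloride F4. Ph2PLi displaces the chloride at the less hindered secondary carbon, and H2O2 gives the allylic diphenylphosphine oxide F5. Its lithium derivative (n-BuLi, THF, −78 °C) adds to 29, and a cold quench gives the β-hydroxy phosphine oxides F6, which are separated by chromatography. The diastereomers whose syn elimination leads to the E alkene are treated with NaH in DMF and give 35.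

3. Step 7. What may go wrong: insufficient discrimination between the two faces of the butenolide by the C5 substituents, slow reduction of the hindered trisubstituted alkene, or hydrogenolysis of the allylic C5–O6 bond. The fallback sets out from 14 and comes back at 15. It is a homogeneous copper hydride conjugate reduction under reagent control: Cu(OAc)2 with one enantiomer of DTBM-SEGPHOS, polymethylhydrosiloxane and t-BuOH in toluene. The ligand enantiomer is chosen so that hydride delivery to C8 anti to Cx is the matched case. No new compound is made on the way.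

**Further compounds**

F1 | step 11 | 3-[(dimethylamino)methyl] derivative of 15 (Mannich base, both C1 epimers) | O=C1O[C@]([C@H](C)CO[Si](C)(C)C(C)(C)C)(CCC2(C)OCCO2)[C@@H](CCCO[Si](C(C)C)(C(C)C)C(C)C)C1CN(C)C
F2 | step 11 | 3-methylene derivative of 15 (α-methylene lactone, dioxolane intact) | O=C1O[C@]([C@H](C)CO[Si](C)(C)C(C)(C)C)(CCC2(C)OCCO2)[C@@H](CCCO[Si](C(C)C)(C(C)C)C(C)C)C1=C
F3 | step 11 | α-methylene lactone with the free 3-oxobutyl chain | O=C1O[C@]([C@H](C)CO[Si](C)(C)C(C)(C)C)(CCC(C)=O)[C@@H](CCCO[Si](C(C)C)(C(C)C)C(C)C)C1=C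
F4 | step 20 | (1R,5S)-1-[(E)-3-chlorobut-1-en-1-yl]-2,5,6,6-tetramethylcyclohex-2-ene (both epimers at the chloride carbon) | CC1=CC[C@H](C)C(C)(C)[C@@H]1/C=C/C(C)Cl
F5 | step 20 | diphenyl{(E)-4-[(1R,5S)-2,5,6,6-tetramethylcyclohex-2-en-1-yl]but-3-en-2-yl}phosphine oxide | CC1=CC[C@H](C)C(C)(C)[C@@H]1/C=C/C(C)P(=O)(c2ccccc2)c3ccccc3
F6 | step 20 | β-hydroxy phosphine oxide adducts of lithiated F5 with 29 (the two new centres as the separated diastereomers) | CC1=CC[C@H](C)C(C)(C)[C@@H]1/C=C/C(C)(P(=O)(c2ccccc2)c3ccccc3)C(O)CC[C@]45CO[C@]([C@H](C)CO[Si](C)(C)C(C)(C)C)(CC[C@]4(C)O[Si](C)(C)C)[C@H]5CCCO[Si](C(C)C)(C(C)C)C(C)C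
F0 | step 7 | none | none
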